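**Plan**

- Retrosynthesis: the pyrone (ring B) is opened at O1–C2 (cyclodehydration) and cut at C2–C3 (crossed Claisen), giving a ring A methyl ketone and a ring C arylacetic ester. The ring C side chain is cut between its CH2 and the future C2 (lateral acylation of a benzylic methyl), ring C itself at C1'–C2' and C3'–C4', and ring A at C4–C4a (acetyl group).
- Enabling feature: ring C is a resorcylate with meta oxygens on C3' and C5', the carboxyl on C2' and the carbon branch on C1'. That is the dehydrogenated form of a 4-methoxycarbonyl-5-methylcyclohexane-1,3-dione, which a malonate and pent-3-en-2-one assemble in one operation.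
- Forward: ring C arises first as the saturated dione (step 1), is aromatised, benzylated and freed to the acid, and its methyl group is extended by one carbon. Ring A ketone is made from 5-heptylresorcinol. The two are joined by a Claisen condensation, the pyrone ring closes last, and hydrogenolysis frees the phenols.
- Design choice: from step 4 on the ring C carboxyl travels as the free acid (carboxylate under base). No ester then sits ortho to the enolisable side chain, where it would invite closure to a naphthalene-1,3-diol.
- Stereochemistry: the target has no stereocentre; the two centres of the dione are racemic and are erased in step 2.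

Key step: step 1

Assumption: (E)-pent-3-en-2-one and 5-heptylresorcinol are bought; dione 4 is drawn in its diketo form although it should exist largely as an enol.

**Route**

Step 1
Reactants: 1 (E)-pent-3-en-2-one; 2 dimethyl malonate
Product: 4 racemic methyl trans-6-methyl-2,4-dioxocyclohexane-1-carboxylate, via Michael adduct 3 (not isolated)
Conditions: NaOMe (1.1 equiv), MeOH, 0 °C → reflux; then 1 M HCl
Reagents that add atoms: none
Why: Sodiomalonate adds in conjugate fashion to C4 of the enone (the future C1'–C2' bond), and after proton transfer the methyl ketone enolate attacks one of the two equivalent ester groups with loss of methoxide (the future C3'–C4' bond), the product being drained as its stabilised dione enolate. This is the classical Michael–Dieckmann annulation of malonates with alk-3-en-2-ones that leads to 5-alkylcyclohexane-1,3-diones and dihydro-resorcylates. The one ring formed is a six-membered carbocycle closed in a 6-exo-trig Claisen-type acylation. The centre at C6 is set without control in the Michael step (racemic), and C1, an epimerisable β-keto ester carbon, should settle trans to the methyl group; both centres disappear on aromatisation. The step needs 1,4- rather than 1,2-addition, secured by the soft malonate anion, and a single mode of ring closure, secured because only the terminal methyl enolate can reach an ester through a six-membered transition state.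

Step 2
Reactants: 4 racemic methyl trans-6-methyl-2,4-dioxocyclohexane-1-carboxylate
Product: 5 methyl 2,4-dihydroxy-6-methylbenzoate
Conditions: I2 (20 mol%), DMSO, 80 °C
Reagents that add atoms: none
Why: Iodination of the enolised dione and loss of HI should give the phenol while DMSO reoxidises HI to iodine, an oxidative aromatisation known for 4-alkoxycarbonyl-5-alkylcyclohexane-1,3-diones, and it places the carboxyl between the methyl branch and an oxygen without any aromatic substitution.

Step 3
Reactants: 5 methyl 2,4-dihydroxy-6-methylbenzoate
Product: 6 methyl 2,4-bis(benzyloxy)-6-methylbenzoate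
Conditions: BnBr (2.4 equiv), K2CO3, DMF, 60 °C
Reagents that add atoms: benzyl bromide, BrCc1ccccc1
Why: Williamson etherification of both phenols, the hydrogen-bonded ortho hydroxyl needing DMF and warming, gives ethers that are stable to all later base and acid steps and fall to hydrogenolysis at the end.

Step 4
Reactants: 6 methyl 2,4-bis(benzyloxy)-6-methylbenzoate
Product: 7 2,4-bis(benzyloxy)-6-methylbenzoic acid
Conditions: KOH, DMSO/H2O, 100 °C; then HCl
Reagents that add atoms: potassium hydroxide, [K+].[OH-]
Why: Saponification of a di-ortho-substituted benzoate is slow but should go with hydroxide in aqueous DMSO, the benzyl ethers being inert to base, and it removes the electrophilic ortho ester before any carbanion chemistry on the side chain.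

Step 5
Reactants: 7 2,4-bis(benzyloxy)-6-methylbenzoic acid
Product: 9 2,4-bis(benzyloxy)-6-(2-methoxy-2-oxoethyl)benzoic acid, via dilithio dianion 8 (not isolated)
Conditions: LiN(iPr)2 (3.2 equiv), THF, −78 → 0 °C; (MeO)2CO, −78 °C; then 1 M HCl
Reagents that add atoms: dimethyl carbonate, COC(=O)OC
Why: Lateral lithiation of an ortho-toluic acid through its carboxylate dianion followed by C-acylation with a carbonate is a known way to homophthalic half-esters; the meta alkoxy groups stabilise the benzylic anion inductively, the third equivalent of base absorbs the acidic product, and the carboxylate cannot be attacked.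

Step 6
Reactants: 10 5-heptylresorcinol
Product: 12 1-(2-heptyl-4,6-dihydroxyphenyl)ethan-1-one, via ketiminium chloride 11 (not isolated)
Conditions: MeCN, ZnCl2, HCl (g), Et2O, 0 °C; then H2O, reflux
Reagents that add atoms: acetonitrile, CC#N; water, O
Why: Hoesch acylation, in which the nitrilium species should attack C4 of the resorcinol (ortho to one hydroxyl, para to the other), as in the acylation of orcinol, and the ketiminium salt is hydrolysed to the ketone.

Step 7
Reactants: 12 1-(2-heptyl-4,6-dihydroxyphenyl)ethan-1-one
Product: 13 1-[4-(benzyloxy)-2-heptyl-6-hydroxyphenyl]ethan-1-one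
Conditions: BnBr (1.05 equiv), K2CO3, acetone, reflux
Reagents that add atoms: benzyl bromide, BrCc1ccccc1
Why: Williamson etherification that should be selective for the para hydroxyl, because the ortho hydroxyl is held in a hydrogen bond to the ketone and is the less acidic and less nucleophilic of the two.

Step 8
Reactants: 9 2,4-bis(benzyloxy)-6-(2-methoxy-2-oxoethyl)benzoic acid; 13 1-[4-(benzyloxy)-2-heptyl-6-hydroxyphenyl]ethan-1-one
Product: 14 2,4-bis(benzyloxy)-6-{4-[4-(benzyloxy)-2-heptyl-6-hydroxyphenyl]-2,4-dioxobutyl}benzoic acid
Conditions: NaH (3.3 equiv), THF, 0 °C → 65 °C; then 1 M HCl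
Reagents that add atoms: none
Why: Crossed Claisen condensation of an ortho-hydroxyacetophenone with an arylacetic ester, the reaction type long used for 1-(2-hydroxyaryl)-4-arylbutane-1,3-diones; base is limited to what phenol, acid and ketone require so that proton exchange stays reversible, the acetyl enolate attacks the unhindered aliphatic ester, the product is removed as a chelated diketonate, and the ring C carboxylate cannot serve as an intramolecular acceptor.

Step 9
Reactants: 14 2,4-bis(benzyloxy)-6-{4-[4-(benzyloxy)-2-heptyl-6-hydroxyphenyl]-2,4-dioxobutyl}benzoic acid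
Product: 15 2,4-bis(benzyloxy)-6-{[7-(benzyloxy)-5-heptyl-4-oxo-4H-chromen-2-yl]methyl}benzoic acid
Conditions: p-TsOH·H2O (10 mol%), toluene, 70 °C
Reagents that add atoms: none
Why: Acid-catalysed cyclodehydration in which the phenol adds to the distal carbonyl through a six-membered hemiketal and water is lost to give the γ-pyrone, expected to be faster than enol-lactonisation by the hindered carboxylic acid.

Step 10
Reactants: 15 2,4-bis(benzyloxy)-6-{[7-(benzyloxy)-5-heptyl-4-oxo-4H-chromen-2-yl]methyl}benzoic acid
Product: 16 siphulin
Conditions: H2 (1 atm), Pd/C (10 wt%), THF/MeOH, rt, stopped after three equivalents of H2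
Reagents that add atoms: none
Why: Hydrogenolysis of the three aryl benzyl ethers over palladium on carbon is neutral, so the decarboxylation-prone 2,4-dihydroxybenzoic acid should survive, and the pyrone double bond, a vinylogous ester, is reduced far more slowly than benzyl ethers are cleaved.

**Compound list**

1 | (E)-pent-3-en-2-one | C/C=C/C(C)=O | starting material
2 | dimethyl malonate | COC(=O)CC(=O)OC | starting material
3 | racemic dimethyl 2-(4-oxopentan-2-yl)propanedioate | COC(=O)C(C(=O)OC)C(C)CC(C)=O | intermediate (not isolated)
4 | racemic methyl trans-6-methyl-2,4-dioxocyclohexane-1-carboxylate (relative configuration shown) | COC(=O)[C@@H]1C(=O)CC(=O)C[C@H]1C | intermediate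
5 | methyl 2,4-dihydroxy-6-methylbenzoate | COC(=O)c1c(C)cc(O)cc1O | intermediate
6 | methyl 2,4-bis(benzyloxy)-6-methylbenzoate | COC(=O)c1c(C)cc(OCc2ccccc2)cc1OCc1ccccc1 | intermediate
7 | 2,4-bis(benzyloxy)-6-methylbenzoic acid | Cc1cc(OCc2ccccc2)cc(OCc2ccccc2)c1C(=O)O | intermediate
8 | lithium 2,4-bis(benzyloxy)-6-(lithiomethyl)benzoate | [Li]Cc1cc(OCc2ccccc2)cc(OCc2ccccc2)c1C(=O)O[Li] | intermediate (not isolated)
9 | 2,4-bis(benzyloxy)-6-(2-methoxy-2-oxoethyl)benzoic acid | COC(=O)Cc1cc(OCc2ccccc2)cc(OCc2ccccc2)c1C(=O)O | intermediate
10 | 5-heptylresorcinol (5-heptylbenzene-1,3-diol) | CCCCCCCc1cc(O)cc(O)c1 | starting material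
11 | 1-(2-heptyl-4,6-dihydroxyphenyl)ethan-1-iminium chloride | CCCCCCCc1cc(O)cc(O)c1C(C)=[NH2+].[Cl-] | intermediate (not isolated)
12 | 1-(2-heptyl-4,6-dihydroxyphenyl)ethan-1-one | CCCCCCCc1cc(O)cc(O)c1C(C)=O | intermediate
13 | 1-[4-(benzyloxy)-2-heptyl-6-hydroxyphenyl]ethan-1-one | CCCCCCCc1cc(OCc2ccccc2)cc(O)c1C(C)=O | intermediate
14 | 2,4-bis(benzyloxy)-6-{4-[4-(benzyloxy)-2-heptyl-6-hydroxyphenyl]-2,4-dioxobutyl}benzoic acid | CCCCCCCc1cc(OCc2ccccc2)cc(O)c1C(=O)CC(=O)Cc1cc(OCc2ccccc2)cc(OCc2ccccc2)c1C(=O)O | intermediate
15 | 2,4-bis(benzyloxy)-6-{[7-(benzyloxy)-5-heptyl-4-oxo-4H-chromen-2-yl]methyl}benzoic acid | CCCCCCCc1cc(OCc2ccccc2)cc2oc(Cc3cc(OCc4ccccc4)cc(OCc4ccccc4)c3C(=O)O)cc(=O)c12 | intermediate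
16 | siphulin, 2-[(5-heptyl-7-hydroxy-4-oxo-4H-chromen-2-yl)methyl]-4,6-dihydroxybenzoic acid | CCCCCCCc1cc(O)cc2oc(Cc3cc(O)cc(O)c3C(=O)O)cc(=O)c12 | target

**Count and risks**

Total steps: 10. Longest linear sequence: 8 (steps 1–5, 8–10).

Steps most likely to fail:

1. Step 8. The methylene of the arylacetic ester is more acidic than the acetyl group, so proton transfer to the ketone enolate may outrun C-acylation and the condensation may stall or the ester may self-condense. The fallback sets out from 13 and 7 and returns at 15. Ketone 13 is heated with N,N-dimethylformamide dimethyl acetal to give the enaminone (E)-1-[4-(benzyloxy)-2-heptyl-6-hydroxyphenyl]-3-(dimethylamino)prop-2-en-1-one F1, which aqueous HCl should close to 7-(benzyloxy)-5-heptyl-4H-chromen-4-one F2. The dilithio dianion 8, generated from 7 as in step 5, is then added to F2 in THF at −78 °C. Conjugate addition at C2 is expected because the C4 carbonyl is screened by the peri heptyl chain, and the carboxylate cannot trap the resulting enolate, so protonation should give racemic 2,4-bis(benzyloxy)-6-{[7-(benzyloxy)-5-heptyl-4-oxo-3,4-dihydro-2H-chromen-2-yl]methyl}benzoic acid F3. Dehydrogenation of F3 with DDQ in refluxing dioxane leads to chromone acid 15.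

2. Step 5. Lateral deprotonation of the carboxylate dianion may be incomplete, or the first-formed ester enolate may be acylated a second time by the carbonate. The fallback sets out from 6 and returns at 9. Ester 6 is deprotonated at the benzylic methyl with LiN(iPr)2 (2.2 equiv) in THF at −78 °C under the direction of the ester group and quenched with dimethyl carbonate to give methyl 2,4-bis(benzyloxy)-6-(2-methoxy-2-oxoethyl)benzoate F4. Both esters are saponified with KOH in aqueous DMSO at 100 °C to give 2,4-bis(benzyloxy)-6-(carboxymethyl)benzoic acid F5. Methanol with catalytic H2SO4 at room temperature should then esterify only the unhindered aliphatic acid and give 9.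

3. Step 10. The pyrone C2–C3 double bond may be reduced during hydrogenolysis, or the liberated resorcylic acid may lose CO2 on prolonged contact with the catalyst. The fallback sets out from 15 and ends at 16: a non-reductive Lewis-acid debenzylation with BCl3 and pentamethylbenzene as cation scavenger in CH2Cl2 at −78 °C, quenched cold with methanol; it makes no new intermediate.

**Further compounds**

F1 | step 8 | (E)-1-[4-(benzyloxy)-2-heptyl-6-hydroxyphenyl]-3-(dimethylamino)prop-2-en-1-one | CCCCCCCc1cc(OCc2ccccc2)cc(O)c1C(=O)/C=C/N(C)C
F2 | step 8 | 7-(benzyloxy)-5-heptyl-4H-chromen-4-one | CCCCCCCc1cc(OCc2ccccc2)cc2occc(=O)c12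
F3 | step 8 | racemic 2,4-bis(benzyloxy)-6-{[7-(benzyloxy)-5-heptyl-4-oxo-3,4-dihydro-2H-chromen-2-yl]methyl}benzoic acid | CCCCCCCc1cc(OCc2ccccc2)cc2OC(Cc3cc(OCc4ccccc4)cc(OCc4ccccc4)c3C(=O)O)CC(=O)c12
F4 | step 5 | methyl 2,4-bis(benzyloxy)-6-(2-methoxy-2-oxoethyl)benzoate | COC(=O)Cc1cc(OCc2ccccc2)cc(OCc2ccccc2)c1C(=O)OC
F5 | step 5 | 2,4-bis(benzyloxy)-6-(carboxymethyl)benzoic acid | OC(=O)Cc1cc(OCc2ccccc2)cc(OCc2ccccc2)c1C(=O)O
F0 | step 10 | none | none
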